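Readings and results come from a simulation for substances that don't exist; the scatter is artificial.

| setting | alpha | flask |
|---|---|---|
| substrate | 0.020 M | 0.020 M |
| reagent | 0.010 M | 0.0100 M |
| remark | the very flask that is asked about, followed so far |  |
| time |  | 40 h |

alpha run (percent of the substrate charged)

| time / h | other mono adduct / % | single product / % |
|---|---|---|
| 4.00 | 32.1 | 7.4 |
| 8.00 | 37.6 | 5.2 |
| 12.0 | 39.9 | 4.3 |
| 15.0 | 40.8 | 3.0 |
| 20.0 | 44.0 | 0 |

(each reading ± 1 percentage point)

- what may be going on: substrate + reagent <-> single product; substrate + reagent -> other mono adduct; reagent + single product -> double product; reagent + other mono adduct -> double product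

1. equivalents of reagent to substrate, everything else as given, that leave most other mono adduct at 40 h
2. the amount of other mono adduct then, in percent of the substrate charged
3. the amount of other mono adduct with the amounts as given

- The pitfall in the alpha run, which is this flask followed so far, is to read 44.0% of other mono adduct at 20.0 h as a stalled rate before counting the reagent.
- In this flask, 50.0% of the substrate charged is the reagent budget: reagent charged over substrate charged, where each mono adduct spends one share and each double product two. Reagent is the limiting reagent, with 0.0100 M against 0.020 M of substrate.
- At 20.0 h, the alpha run reads 44.0% of other mono adduct and 0% of single product, so these two together hold 44.0% of the substrate charged, against the budget of 50.0%.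
- We assume that free reagent is negligible by then, so the gap is double product at two shares each, 3.00%. We further assume that the two mono adducts' sum ends up as other mono adduct, and on that assumption we commit to 44.0% of it at 40 h.
- The weak link is one pair of readings, whose sum scatters by 1.4 percentage points. We reforge it with the sums 44.2%, 43.8% and 44.0% at 12.0 h, 15.0 h and 20.0 h, which are flat within that scatter. Their mean, 44.0%, carries 0.82 points and leaves our number standing.
- The forecast puts 45% on the flask as charged, 1 point above ours. It gives 1.05 equiv as the best charge with 66% there, saying “Residual substrate, leftover single product and leakage through it trim the yield”.

    substrate + reagent ⇌ single product (K = 200 /M, k = 0.0140 /M/s)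
    substrate + reagent → other mono adduct (k = 0.0180 /M/s)
    reagent + single product → double product (k = 0.00900 /M/s)
    reagent + other mono adduct → double product (k = 2.20 × 10⁻⁴ /M/s)

- The simulation gives 43.7% as charged, and 73.4% at 1.18 equiv. In this flask, half the turnover to other mono adduct was done by 0.863 h, and by 20.0 h, with reagent at 0.526% of its own charge, single product stood at 1.16%, down from 10.5% at 4.00 h. At 40.0 h the budget of this flask is met by 43.7% of other mono adduct, two shares of 3.09% double product, and the traces of single product and free reagent: together 50.0%. In the neighbour with 0.0080 M of substrate the budget is 125%, and 77.7% of other mono adduct, two shares of 19.2% double product, 0.424% of single product and free reagent worth 8.48% of substrate add up to 125%.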